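The 2,2-dimethyl-2H-pyran is cut last, across its O1–C2 and C4–C4a bonds, which leads back to a methylene-bridged ring A/ring B dimer and 3-methylbut-2-enal. The key step exploits the one hydrogen-bearing carbon of aromatic ring A, flanked by the free hydroxyl ortho to the butanoyl group and by the methoxymethyl-protected oxygen para to it. Condensation there and oxa-6π electrocyclisation of the derived o-quinone methide make both bonds and the pyran ring in one operation, closing only onto the ortho oxygen. The precursor joins 4-O-methoxymethyl butanoylphloroglucinol (ring A) to an (R)-configured 2-acetyl-4-geranyl-4-methyl triketone (ring B) through a Mannich-derived CH2 bridge.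

Key step: step 9

Assumption: pig liver esterase is taken to deliver the (R)-half ester 8, the sense expected for 2-methylmalonates whose second substituent is a long lipophilic chain; sense and enantiomeric purity are to be checked on 8 before it is carried on.
Locants: ring A is numbered from the butanoyl-bearing carbon (C1), so O4 is the oxygen para to butanoyl; ring B compounds are drawn in the enol form of the target SMILES.

Step 1
Reactants: 1 phloroglucinol; 2 butanoyl chloride
Product: 3 1-(2,4,6-trihydroxyphenyl)butan-1-one
Conditions: AlCl3 (3.5 equiv), CH2Cl2/MeNO2, 0 → 40 °C; then ice/aq. HCl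
Reagents that add atoms: none
Why: Friedel–Crafts C-acylation of the strongly activated, threefold-symmetric arene, in which the first acyl group deactivates the ring so that monoacylation should dominate.

Step 2
Reactants: 3 1-(2,4,6-trihydroxyphenyl)butan-1-one
Product: 4 1-[2,6-dihydroxy-4-(methoxymethoxy)phenyl]butan-1-one
Conditions: MOMCl (1.0 equiv), i-Pr2NEt (1.1 equiv), THF, −10 → 0 °C
Reagents that add atoms: chloromethyl methyl ether, COCCl
Why: Williamson-type O-alkylation should take the 4-hydroxyl, which is the most acidic (para to the carbonyl) and the only one neither flanked by nor hydrogen-bonded to the butanoyl group, and the product keeps the mirror symmetry that makes C3 and C5 equivalent.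

Step 3
Reactants: 5 dimethyl methylmalonate; 6 geranyl bromide
Product: 7 dimethyl 2-[(2E)-3,7-dimethylocta-2,6-dien-1-yl]-2-methylpropanedioate
Conditions: NaH (1.1 equiv), THF/DMF, 0 °C; then 6, 0 °C → rt
Reagents that add atoms: none
Why: SN2 C-alkylation of the sodium malonate enolate at the primary allylic bromide should give the prochiral quaternary diester with the E-alkene untouched.

Step 4
Reactants: 7 dimethyl 2-[(2E)-3,7-dimethylocta-2,6-dien-1-yl]-2-methylpropanedioate
Product: 8 (2R,4E)-2-(methoxycarbonyl)-2,5,9-trimethyldeca-4,8-dienoic acid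
Conditions: pig liver esterase, 0.1 M phosphate buffer pH 7.5/DMSO (9:1), 25–30 °C, pH-stat (1 M NaOH, 1 equiv); then aq. HCl to pH 2, EtOAc
Reagents that add atoms: water, O
Why: Enzymatic desymmetrisation (esterase hydrolysis of one of two enantiotopic ester groups) creates the quaternary stereocenter, the active site selecting the ester group and hence the (R) configuration, and the carboxylate formed is not hydrolysed further.

Step 5
Reactants: 8 (2R,4E)-2-(methoxycarbonyl)-2,5,9-trimethyldeca-4,8-dienoic acid; 9 pentane-2,4-dione (acetylacetone)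
Product: 11 methyl (2R,4E)-2-(3,5-dioxohexanoyl)-2,5,9-trimethyldeca-4,8-dienoate, via acyl imidazolide 10 (not isolated)
Conditions: 1,1'-carbonyldiimidazole (1.1 equiv), THF, rt; then added at −78 °C to 9 (4 equiv) pretreated with LiN(i-Pr)2 (8 equiv, commercial solution), THF, −78 → −20 °C; aq. HCl quench
Reagents that add atoms: none
Why: Activation of the acid as its acyl imidazolide followed by Claisen-type C-acylation of the β-diketone dianion at its terminal, more nucleophilic carbon should succeed because the acyl imidazole is far more electrophilic than the neighbouring methyl ester, and the quaternary center cannot epimerise.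

Step 6
Reactants: 11 methyl (2R,4E)-2-(3,5-dioxohexanoyl)-2,5,9-trimethyldeca-4,8-dienoate
Product: 12 (4R)-2-acetyl-4-[(2E)-3,7-dimethylocta-2,6-dien-1-yl]-3,5-dihydroxy-4-methylcyclohexa-2,5-dien-1-one
Conditions: KOt-Bu (3 equiv), THF, 0 °C → rt; then 1 M HCl
Reagents that add atoms: none
Why: Dieckmann (intramolecular Claisen) condensation, in which the carbon between the two distal ketones attacks the methyl ester in a 6-exo-trig closure driven by the stabilised tetracarbonyl enolate, places the acetyl group next to the former ester carbon and so carries the (R) center of 11 into (4R)-12 without touching it.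

Step 7
Reactants: 12 (4R)-2-acetyl-4-[(2E)-3,7-dimethylocta-2,6-dien-1-yl]-3,5-dihydroxy-4-methylcyclohexa-2,5-dien-1-one
Product: 13 (4R)-2-acetyl-6-[(dimethylamino)methyl]-4-[(2E)-3,7-dimethylocta-2,6-dien-1-yl]-3,5-dihydroxy-4-methylcyclohexa-2,5-dien-1-one
Conditions: Me2N=CH2+ I− (1.05 equiv), Et3N (1.0 equiv), CH2Cl2, 0 °C → rt
Reagents that add atoms: dimethyl(methylidene)ammonium iodide, C=[N+](C)C.[I-]
Why: Mannich reaction of the acidic triketone enol with the preformed iminium salt should occur at C6, the only unsubstituted ring carbon.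

Step 8
Reactants: 13 (4R)-2-acetyl-6-[(dimethylamino)methyl]-4-[(2E)-3,7-dimethylocta-2,6-dien-1-yl]-3,5-dihydroxy-4-methylcyclohexa-2,5-dien-1-one; 4 1-[2,6-dihydroxy-4-(methoxymethoxy)phenyl]butan-1-one
Product: 15 (4R)-2-acetyl-6-{[3-butanoyl-2,4-dihydroxy-6-(methoxymethoxy)phenyl]methyl}-4-[(2E)-3,7-dimethylocta-2,6-dien-1-yl]-3,5-dihydroxy-4-methylcyclohexa-2,5-dien-1-one, via enetrione 14 (not isolated)
Conditions: 4 (2.5 equiv), 1,4-dioxane, 80 °C, N2
Reagents that add atoms: none
Why: Mannich-base exchange, in which thermal loss of dimethylamine gives the electrophilic exocyclic enetrione 14 and one of the two equivalent ring carbons of 4 captures it (conjugate addition/Friedel–Crafts-type C-alkylation, then rearomatisation), should give the mono-bridged dimer because the excess of symmetric 4 suppresses double alkylation.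

Step 9
Reactants: 15 (4R)-2-acetyl-6-{[3-butanoyl-2,4-dihydroxy-6-(methoxymethoxy)phenyl]methyl}-4-[(2E)-3,7-dimethylocta-2,6-dien-1-yl]-3,5-dihydroxy-4-methylcyclohexa-2,5-dien-1-one; 16 3-methylbut-2-enal
Product: 18 (4R)-2-acetyl-6-{[8-butanoyl-7-hydroxy-5-(methoxymethoxy)-2,2-dimethyl-2H-chromen-6-yl]methyl}-4-[(2E)-3,7-dimethylocta-2,6-dien-1-yl]-3,5-dihydroxy-4-methylcyclohexa-2,5-dien-1-one, via o-quinone methide 17 (not isolated)
Conditions: 16 (3 equiv), piperidinium acetate (0.5 equiv), toluene, 80 °C, N2
Reagents that add atoms: none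
Why: Piperidinium acetate turns 16 into its iminium ion, which is attacked in 1,2-fashion by C3 of ring A, the only hydrogen-bearing ring carbon of 15 (ring B has none), and loss of piperidine gives o-quinone methide 17, whose carbonyl is the former O2. As a 1-oxatriene, 17 closes by thermal disrotatory oxa-6π electrocyclisation to the six-membered 2H-pyran and ring A rearomatises; the bonds formed are ring A C3 to pyran C4 and O2 to pyran C2. The closest known reaction type is the amine-salt-mediated condensation of acylphloroglucinols and resorcinols with α,β-unsaturated aldehydes to 2H-chromenes (Knoevenagel-type condensation, then oxa-6π electrocyclisation; a formal [3+3] annulation). No stereocenter is formed and the quaternary center of ring B is not involved. The step needs control of the direction of closure, which the methoxymethyl ether on O4 secures, since that oxygen cannot become a quinone methide carbonyl and only the hydroxyl ortho to butanoyl can. A secondary ammonium acetate is chosen because primary amines condense with the 2-acetyl triketone of ring B to stable vinylogous amides, and the moderate temperature limits redistribution of the methylene bridge.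

Step 10
Reactants: 18 (4R)-2-acetyl-6-{[8-butanoyl-7-hydroxy-5-(methoxymethoxy)-2,2-dimethyl-2H-chromen-6-yl]methyl}-4-[(2E)-3,7-dimethylocta-2,6-dien-1-yl]-3,5-dihydroxy-4-methylcyclohexa-2,5-dien-1-one
Product: 19 (4R)-2-acetyl-6-[(8-butanoyl-5,7-dihydroxy-2,2-dimethyl-2H-chromen-6-yl)methyl]-4-[(2E)-3,7-dimethylocta-2,6-dien-1-yl]-3,5-dihydroxy-4-methylcyclohexa-2,5-dien-1-one
Conditions: HCl (1.25 M in MeOH, 5 equiv), THF, 0 °C → rt
Reagents that add atoms: none
Why: Acid-catalysed transacetalisation of the aryl methoxymethyl ether, with methanol as acceptor, should free the phenol, and running it cold and dilute keeps the chromene C3=C4 bond, the geranyl alkenes and the methylene bridge from being protonated; the quaternary center is not involved.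

Compound list
1 | phloroglucinol (benzene-1,3,5-triol) | Oc1cc(O)cc(O)c1 | starting material
2 | butanoyl chloride | CCCC(Cl)=O | starting material
3 | 1-(2,4,6-trihydroxyphenyl)butan-1-one | CCCC(=O)c1c(O)cc(O)cc1O | intermediate
4 | 1-[2,6-dihydroxy-4-(methoxymethoxy)phenyl]butan-1-one | CCCC(=O)c1c(O)cc(OCOC)cc1O | intermediate
5 | dimethyl methylmalonate | COC(=O)C(C)C(=O)OC | starting material
6 | geranyl bromide, (2E)-1-bromo-3,7-dimethylocta-2,6-diene | BrC/C=C(\C)CCC=C(C)C | starting material
7 | dimethyl 2-[(2E)-3,7-dimethylocta-2,6-dien-1-yl]-2-methylpropanedioate | COC(=O)C(C)(C/C=C(\C)CCC=C(C)C)C(=O)OC | intermediate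
8 | (2R,4E)-2-(methoxycarbonyl)-2,5,9-trimethyldeca-4,8-dienoic acid | COC(=O)[C@](C)(C/C=C(\C)CCC=C(C)C)C(O)=O | intermediate
9 | pentane-2,4-dione (acetylacetone) | CC(=O)CC(C)=O | starting material
10 | acyl imidazolide, methyl (2R,4E)-2-(1H-imidazole-1-carbonyl)-2,5,9-trimethyldeca-4,8-dienoate (formed in the flask) | COC(=O)[C@](C)(C/C=C(\C)CCC=C(C)C)C(=O)n1ccnc1 | intermediate
11 | methyl (2R,4E)-2-(3,5-dioxohexanoyl)-2,5,9-trimethyldeca-4,8-dienoate | COC(=O)[C@](C)(C/C=C(\C)CCC=C(C)C)C(=O)CC(=O)CC(C)=O | intermediate
12 | ring B triketone, (4R)-2-acetyl-4-[(2E)-3,7-dimethylocta-2,6-dien-1-yl]-3,5-dihydroxy-4-methylcyclohexa-2,5-dien-1-one | CC(=O)C1=C(O)[C@](C)(C/C=C(\C)CCC=C(C)C)C(O)=CC1=O | intermediate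
13 | ring B Mannich base, (4R)-2-acetyl-6-[(dimethylamino)methyl]-4-[(2E)-3,7-dimethylocta-2,6-dien-1-yl]-3,5-dihydroxy-4-methylcyclohexa-2,5-dien-1-one | CN(C)CC1=C(O)[C@@](C)(C/C=C(\C)CCC=C(C)C)C(O)=C(C(C)=O)C1=O | intermediate
14 | enetrione, (6S)-4-acetyl-6-[(2E)-3,7-dimethylocta-2,6-dien-1-yl]-5-hydroxy-6-methyl-2-methylidenecyclohex-4-ene-1,3-dione (formed in the flask; same spatial arrangement as 13, the descriptor changes only through the priorities) | C=C1C(=O)[C@@](C)(C/C=C(\C)CCC=C(C)C)C(O)=C(C(C)=O)C1=O | intermediate
15 | bridged dimer, (4R)-2-acetyl-6-{[3-butanoyl-2,4-dihydroxy-6-(methoxymethoxy)phenyl]methyl}-4-[(2E)-3,7-dimethylocta-2,6-dien-1-yl]-3,5-dihydroxy-4-methylcyclohexa-2,5-dien-1-one | CCCC(=O)c1c(O)cc(OCOC)c(CC2=C(O)[C@@](C)(C/C=C(\C)CCC=C(C)C)C(O)=C(C(C)=O)C2=O)c1O | intermediate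
16 | 3-methylbut-2-enal | CC(C)=CC=O | starting material
17 | o-quinone methide of 15 (formed in the flask): ring A C2 is a carbonyl and C3 carries an exocyclic (Z)-3-methylbut-2-enylidene group; ring B unchanged, (R) | CCCC(=O)C1=C(O)C(CC2=C(O)[C@@](C)(C/C=C(\C)CCC=C(C)C)C(O)=C(C(C)=O)C2=O)=C(OCOC)/C(=C/C=C(C)C)C1=O | intermediate
18 | mono-methoxymethyl ether of the target, (4R)-2-acetyl-6-{[8-butanoyl-7-hydroxy-5-(methoxymethoxy)-2,2-dimethyl-2H-chromen-6-yl]methyl}-4-[(2E)-3,7-dimethylocta-2,6-dien-1-yl]-3,5-dihydroxy-4-methylcyclohexa-2,5-dien-1-one | CCCC(=O)c1c(O)c(CC2=C(O)[C@@](C)(C/C=C(\C)CCC=C(C)C)C(O)=C(C(C)=O)C2=O)c(OCOC)c2c1OC(C)(C)C=C2 | intermediate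
19 | (4R)-2-acetyl-6-[(8-butanoyl-5,7-dihydroxy-2,2-dimethyl-2H-chromen-6-yl)methyl]-4-[(2E)-3,7-dimethylocta-2,6-dien-1-yl]-3,5-dihydroxy-4-methylcyclohexa-2,5-dien-1-one | CCCC(=O)c1c(O)c(CC2=C(O)[C@@](C)(C/C=C(\C)CCC=C(C)C)C(O)=C(C(C)=O)C2=O)c(O)c2c1OC(C)(C)C=C2 | target

Total step count: 10.
Longest linear sequence: 8 steps (steps 3 to 10, from 5 and 6); the ring A branch (steps 1 and 2) joins at step 8.

Steps most likely to fail

Step 9 (key step). The methylene bridge may redistribute by retro-Friedel–Crafts cleavage and recombination under amine and heat before the pyran has closed. The amine may also be captured by the acetyl triketone of ring B, and the aldehyde may self-condense, so that conversion stalls. The fallback sets out from 4 and 16 and comes back at 18. The pyran is closed on the monomer, where there is no bridge to redistribute and no triketone. Under the same ammonium acetate conditions, 4 and 16 should give, through the monomer o-quinone methide F6, the chromene 1-[7-hydroxy-5-(methoxymethoxy)-2,2-dimethyl-2H-chromen-8-yl]butan-1-one F7. F7 has one remaining ring CH (C6), which is then alkylated by enetrione 14 released from Mannich base 13 (1,4-dioxane, 80 °C) to give 18.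

Step 4. The very lipophilic diester may be taken up by the enzyme too slowly, or the two enantiotopic ester groups may be distinguished poorly or in the opposite sense, leaving 8 of low enantiomeric purity. The fallback sets out from 7 and comes back at 12. Diester 7 is acylated directly by the dilithium dianion of 9 (LiN(i-Pr)2, THF, 0 °C → rt), one ester group serving as acyl donor, to give the racemic triketo ester F1. KOt-Bu in THF closes F1 to the racemic ring B triketone F2. F2 is resolved by preparative chromatography on a chiral stationary phase (amylose carbamate phase, CO2/MeOH with an acidic modifier). The (4R)-enantiomer is 12 and the (4S)-enantiomer F3 is set aside. The configuration is assigned by circular dichroism or by carrying a sample through to 19.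

Step 8. Ring A may be alkylated at both equivalent carbons, or retro-Mannich cleavage may free ring B, which then captures the enetrione and gives symmetric dimers. The fallback sets out from 4 and comes back at 15, reversing the polarity of the one-carbon unit. Compound 4 is mono-aminomethylated with dimethyl(methylidene)ammonium iodide (1.0 equiv, Et3N, CH2Cl2, 0 °C) to the ring A Mannich base F4. F4 is heated with 12 (toluene, 100 °C); the acidic triketone protonates the amine, dimethylamine is lost and the ring A o-quinone methide F5 forms. F5 is captured by the single unsubstituted ring carbon of 12 to give 15. Ring B has only one reactive site, so double alkylation is excluded.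

Further compounds
F1 | step 4 | racemic methyl (4E)-2-(3,5-dioxohexanoyl)-2,5,9-trimethyldeca-4,8-dienoate | COC(=O)C(C)(C/C=C(\C)CCC=C(C)C)C(=O)CC(=O)CC(C)=O
F2 | step 4 | racemic 2-acetyl-4-[(2E)-3,7-dimethylocta-2,6-dien-1-yl]-3,5-dihydroxy-4-methylcyclohexa-2,5-dien-1-one | CC(=O)C1=C(O)C(C)(C/C=C(\C)CCC=C(C)C)C(O)=CC1=O
F3 | step 4 | (4S)-2-acetyl-4-[(2E)-3,7-dimethylocta-2,6-dien-1-yl]-3,5-dihydroxy-4-methylcyclohexa-2,5-dien-1-one | CC(=O)C1=C(O)[C@@](C)(C/C=C(\C)CCC=C(C)C)C(O)=CC1=O
F4 | step 8 | 1-{3-[(dimethylamino)methyl]-2,6-dihydroxy-4-(methoxymethoxy)phenyl}butan-1-one | CCCC(=O)c1c(O)cc(OCOC)c(CN(C)C)c1O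
F5 | step 8 | ring A o-quinone methide, 2-butanoyl-3-hydroxy-5-(methoxymethoxy)-6-methylidenecyclohexa-2,4-dien-1-one | CCCC(=O)C1=C(O)C=C(OCOC)C(=C)C1=O
F6 | step 9 | monomer o-quinone methide, (6Z)-2-butanoyl-3-hydroxy-5-(methoxymethoxy)-6-(3-methylbut-2-en-1-ylidene)cyclohexa-2,4-dien-1-one | CCCC(=O)C1=C(O)C=C(OCOC)/C(=C/C=C(C)C)C1=O
F7 | step 9 | 1-[7-hydroxy-5-(methoxymethoxy)-2,2-dimethyl-2H-chromen-8-yl]butan-1-one | CCCC(=O)c1c(O)cc(OCOC)c2c1OC(C)(C)C=C2
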